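## Retrosynthetic overview

1. The target (germacrane numbering) is taken back to the silyl-protected macrocyclic lactone 24; the C1–C10 oxirane (hydroxyl-directed epoxidation), the free C14 alcohol and the C11=C13 methylene are late-stage adjustments.
2. The strategy rests on the C1–C2 bond of the ten-membered carbocycle (C1–C10). It joins the vinylic C1 of the ring-trans C1=C10 alkene to the plain methylene C2, and the two arms it connects hang on the adjacent carbons C6 and C7 of the trans-fused γ-lactone (O–C6–C7–C11–C12). This bond is cut as a B-alkyl Suzuki pair: alkylborane at C2, alkenyl iodide at C1 (precursor 22).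
3. In 22, C14 and the C1 iodide come from a silylmethyl carbocupration–iodination of a C10≡C1 alkyne, C8 from a catalytic asymmetric propargylation of a C8 aldehyde, and the Z-diene from an iodo-Wittig olefination followed by Stille vinylation.
4. C7 is set by anti conjugate addition of lithiated 1,3-dithiane (masked C8 aldehyde) to the silyl ether of (S)-5-(hydroxymethyl)butenolide, which supplies C6.
5. Ring order: γ-lactone (present from the start), ten-membered carbocycle (step 13), oxirane (step 17).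

Key step: step 13

Remark: germacrane numbering is used throughout (lactone O–C6, C7, C11, C12=O; C13 the exocyclic methylene; C14 the hydroxymethyl carbon on C10; C15 the methyl on C4), and (R)-TRIP is assumed to direct the allenylboronate to the Re face of the C8 aldehyde as it does with simple aldehydes.

## Route

Step 1
Reactants: 1 (S)-5-(hydroxymethyl)furan-2(5H)-one
Product: 2 (S)-5-{[(tert-butyldimethylsilyl)oxy]methyl}furan-2(5H)-one
Conditions: TBSCl, imidazole, CH2Cl2, 0 °C to rt
Reagents that add atoms: tert-butyldimethylsilyl chloride, C[Si](C)(Cl)C(C)(C)C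
Why: Imidazole-mediated silylation of a primary alcohol is reliable under conditions too mild to enolise the butenolide, and the bulky ether later shields one face of the ring.

Step 2
Reactants: 2 (S)-5-{[(tert-butyldimethylsilyl)oxy]methyl}furan-2(5H)-one; 3 1,3-dithiane
Product: 5 (4S,5S)-5-{[(tert-butyldimethylsilyl)oxy]methyl}-4-(1,3-dithian-2-yl)dihydrofuran-2(3H)-one, via lithium enolate 4 (not isolated)
Conditions: n-BuLi, THF, −30 °C; HMPA, then 2, −78 °C; AcOH, −78 °C
Reagents that add atoms: none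
Why: Michael addition of the sulfur-stabilised 2-lithio-1,3-dithiane, steered to the 1,4-mode by HMPA, should occur anti to the silyloxymethyl group on C6 and so set C7 trans to C6 by substrate control; the enolate is then protonated.

Step 3
Reactants: 5 (4S,5S)-5-{[(tert-butyldimethylsilyl)oxy]methyl}-4-(1,3-dithian-2-yl)dihydrofuran-2(3H)-one
Product: 6 (4S,5S)-4-(1,3-dithian-2-yl)-5-(hydroxymethyl)dihydrofuran-2(3H)-one
Conditions: HF·pyridine, pyridine, THF, 0 °C to rt
Reagents that add atoms: none
Why: Buffered fluoride desilylation frees the primary alcohol without the basic alkoxide that could trigger translactonisation.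

Step 4
Reactants: 6 (4S,5S)-4-(1,3-dithian-2-yl)-5-(hydroxymethyl)dihydrofuran-2(3H)-one
Product: 7 (2S,3S)-3-(1,3-dithian-2-yl)-5-oxotetrahydrofuran-2-carbaldehyde
Conditions: (COCl)2, DMSO, CH2Cl2, −78 °C; Et3N, −78 to −20 °C
Reagents that add atoms: none
Why: Swern oxidation tolerates the thioacetal and, at low temperature, should leave the C6 centre (α to the new aldehyde) intact; epimerisation would in any case lead to the less stable cis lactone.

Step 5
Reactants: 7 (2S,3S)-3-(1,3-dithian-2-yl)-5-oxotetrahydrofuran-2-carbaldehyde; 8 ethyltriphenylphosphonium iodide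
Product: 9 (4S,5S)-4-(1,3-dithian-2-yl)-5-[(Z)-2-iodoprop-1-en-1-yl]dihydrofuran-2(3H)-one
Conditions: 8, n-BuLi, THF, rt; I2, −78 °C; NaN(SiMe3)2, −78 to −20 °C; then 7, −78 °C
Reagents that add atoms: iodine, II
Why: The Stork–Zhao type iodo-Wittig olefination with the unstabilised (1-iodoethylidene)phosphorane proceeds through the kinetic cis-oxaphosphetane and should give the Z iodoalkene (iodine cis to C6) that fixes the C4=C5 geometry.

Step 6
Reactants: 9 (4S,5S)-4-(1,3-dithian-2-yl)-5-[(Z)-2-iodoprop-1-en-1-yl]dihydrofuran-2(3H)-one; 10 tributyl(vinyl)stannane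
Product: 11 (4S,5R)-4-(1,3-dithian-2-yl)-5-[(1Z)-2-methylbuta-1,3-dien-1-yl]dihydrofuran-2(3H)-one
Conditions: PdCl2(MeCN)2 (5 mol %), DMF, rt
Reagents that add atoms: none
Why: Stille coupling of an alkenyl iodide with a vinylstannane is neutral and stereoretentive, so the Z geometry is carried into the diene; oxidative addition to C–I at room temperature should outrun ionisation of the allylic lactone C6–O bond.

Step 7
Reactants: 11 (4S,5R)-4-(1,3-dithian-2-yl)-5-[(1Z)-2-methylbuta-1,3-dien-1-yl]dihydrofuran-2(3H)-one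
Product: 12 (2R,3S)-2-[(1Z)-2-methylbuta-1,3-dien-1-yl]-5-oxotetrahydrofuran-3-carbaldehyde
Conditions: MeI, CaCO3, MeCN/H2O (9:1), rt to 35 °C; used crude
Reagents that add atoms: water, O
Why: Alkylative thioacetal hydrolysis (S-methylation, then hydrolysis) is non-oxidative, so the diene survives, and the CaCO3-buffered medium should limit epimerisation at C7 and β-elimination of the lactone carboxylate from the C8 aldehyde.

Step 8
Reactants: 12 (2R,3S)-2-[(1Z)-2-methylbuta-1,3-dien-1-yl]-5-oxotetrahydrofuran-3-carbaldehyde; 13 allenylboronic acid pinacol ester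
Product: 15 (4R,5R)-4-[(1R)-1-hydroxybut-3-yn-1-yl]-5-[(1Z)-2-methylbuta-1,3-dien-1-yl]dihydrofuran-2(3H)-one, via O-pinacolboryl ether 14 (not isolated)
Conditions: (R)-TRIP (10 mol %), 4 Å molecular sieves, cyclohexane/toluene, 0 °C to rt; aq. NaHCO3 work-up
Reagents that add atoms: none
Why: Chiral phosphoric acid catalysed propargylation with an allenylboronate runs through a closed six-membered SE2' transition state under non-basic conditions that spare the elimination-prone aldehyde; the catalyst is expected to direct attack to the Re face of C8 and give the 8R carbinol, the inherent bias of the C7 centre being uncertain.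

Step 9
Reactants: 15 (4R,5R)-4-[(1R)-1-hydroxybut-3-yn-1-yl]-5-[(1Z)-2-methylbuta-1,3-dien-1-yl]dihydrofuran-2(3H)-one; 16 isobutyryl chloride
Product: 17 (1R)-1-{(2R,3R)-2-[(1Z)-2-methylbuta-1,3-dien-1-yl]-5-oxotetrahydrofuran-3-yl}but-3-yn-1-yl 2-methylpropanoate
Conditions: pyridine, DMAP (cat.), CH2Cl2, 0 °C
Reagents that add atoms: none
Why: DMAP-catalysed acylation of the secondary alcohol installs the C8 isobutyrate without touching the C8–O bond, so the configuration is retained.

Step 10
Reactants: 17 (1R)-1-{(2R,3R)-2-[(1Z)-2-methylbuta-1,3-dien-1-yl]-5-oxotetrahydrofuran-3-yl}but-3-yn-1-yl 2-methylpropanoate; 18 (chloromethyl)(isopropoxy)dimethylsilane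
Product: 20 (1R,3Z)-4-iodo-3-{[isopropoxy(dimethyl)silyl]methyl}-1-{(2R,3R)-2-[(1Z)-2-methylbuta-1,3-dien-1-yl]-5-oxotetrahydrofuran-3-yl}but-3-en-1-yl 2-methylpropanoate, via alkenylcopper 19 (not isolated)
Conditions: 18, Mg, THF, rt; CuBr·SMe2, Et2O/Me2S, −45 °C; then 17, −45 to −20 °C; I2, −60 to 0 °C
Reagents that add atoms: iodine, II
Why: Normant carbocupration adds the α-silylalkylcopper syn across the terminal alkyne with the new C–C bond at the internal carbon C10 and copper on C1, and iodinolysis with retention then places iodine cis to the C14 methylene and trans to C9; organocopper reagents of this kind do not attack esters at these temperatures.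

Step 11
Reactants: 20 (1R,3Z)-4-iodo-3-{[isopropoxy(dimethyl)silyl]methyl}-1-{(2R,3R)-2-[(1Z)-2-methylbuta-1,3-dien-1-yl]-5-oxotetrahydrofuran-3-yl}but-3-en-1-yl 2-methylpropanoate
Product: 21 (1R,3Z)-3-(hydroxymethyl)-4-iodo-1-{(2R,3R)-2-[(1Z)-2-methylbuta-1,3-dien-1-yl]-5-oxotetrahydrofuran-3-yl}but-3-en-1-yl 2-methylpropanoate
Conditions: 30% H2O2, KF, KHCO3, THF/MeOH, 0 °C to rt
Reagents that add atoms: hydrogen peroxide, OO
Why: Tamao oxidation converts the alkoxysilyl C–Si bond into C–OH by fluoride-assisted peroxide rearrangement at the primary carbon; the alkenyl iodide and the diene are inert to the buffered peroxide.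

Step 12
Reactants: 21 (1R,3Z)-3-(hydroxymethyl)-4-iodo-1-{(2R,3R)-2-[(1Z)-2-methylbuta-1,3-dien-1-yl]-5-oxotetrahydrofuran-3-yl}but-3-en-1-yl 2-methylpropanoate
Product: 22 (1R,3Z)-3-{[(tert-butyldimethylsilyl)oxy]methyl}-4-iodo-1-{(2R,3R)-2-[(1Z)-2-methylbuta-1,3-dien-1-yl]-5-oxotetrahydrofuran-3-yl}but-3-en-1-yl 2-methylpropanoate
Conditions: TBSCl, imidazole, CH2Cl2, 0 °C
Reagents that add atoms: tert-butyldimethylsilyl chloride, C[Si](C)(Cl)C(C)(C)C
Why: Silylation masks the C14 alcohol so that it neither consumes 9-BBN nor forms an alkoxide during the later enolate chemistry.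

Step 13
Reactants: 22 (1R,3Z)-3-{[(tert-butyldimethylsilyl)oxy]methyl}-4-iodo-1-{(2R,3R)-2-[(1Z)-2-methylbuta-1,3-dien-1-yl]-5-oxotetrahydrofuran-3-yl}but-3-en-1-yl 2-methylpropanoate
Product: 24 (6R,7R,8R)-14-[(tert-butyldimethylsilyl)oxy]-8-(isobutyryloxy)germacra-1(10),4-dien-12,6-olide (ring-trans C1=C10 with C2 cis to C14; C4=C5 Z), via C2 alkylborane 23 (not isolated)
Conditions: 9-BBN, THF, 0 °C to rt; then slow addition to PdCl2(dppf) (20 mol %), AsPh3, Cs2CO3, DMF/THF/H2O, rt to 45 °C, final 0.002 M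
Reagents that add atoms: none
Why: 9-BBN adds anti-Markovnikov to the only monosubstituted alkene (C2=C3) and puts boron on C2; zerovalent palladium then inserts into the C1–I bond with retention, the base-activated borane transfers the primary C2 alkyl group to palladium, and reductive elimination forms C1–C2. The closest known reaction type is the B-alkyl Suzuki–Miyaura macrocyclisation of a 9-BBN alkylborane onto an alkenyl iodide. The ten-membered carbocycle closes by this intramolecular sp3–sp2 coupling, with both bonding carbons becoming ring members, through an eleven-membered palladacycle, and slow addition at high dilution should favour it over oligomerisation. No stereocentre is formed; the C4=C5 (Z) and C1=C10 (ring-trans) geometries are fixed beforehand and are retained through oxidative addition and reductive elimination. The step needs hydroboration at C2=C3 only, which the steric demand of 9-BBN secures against the trisubstituted C4=C5 and the iodoalkene, and ring closure over intermolecular coupling, which is helped by the two arms starting from the adjacent lactone carbons C6 and C7. Oxidative addition to the alkenyl iodide should also be much faster than ionisation of the allylic C6–O lactone bond.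

Step 14
Reactants: 24 (6R,7R,8R)-14-[(tert-butyldimethylsilyl)oxy]-8-(isobutyryloxy)germacra-1(10),4-dien-12,6-olide
Product: 26 11-[(dimethylamino)methyl] derivative of 24 (mixture of C11 epimers), via lithium enolate 25 (not isolated)
Conditions: LiN(SiMe3)2, THF, −78 °C; Eschenmoser's salt, −78 to 0 °C
Reagents that add atoms: N,N-dimethylmethyleneiminium iodide (Eschenmoser's salt), C=[N+](C)C.[I-]
Why: The Mannich reaction of the lactone enolate should be selective because the lactone CH2 (C11) is more acidic and less hindered than the isobutyrate methine; the new C11 centre is destroyed in the next step, so its configuration does not matter.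

Step 15
Reactants: 26 11-[(dimethylamino)methyl] derivative of 24
Product: 28 (6R,7R,8R)-14-[(tert-butyldimethylsilyl)oxy]-8-(isobutyryloxy)germacra-1(10),4,11(13)-trien-12,6-olide, via trimethylammonium iodide 27 (not isolated)
Conditions: MeI, MeOH, rt; then NaHCO3, CH2Cl2/H2O, rt
Reagents that add atoms: none
Why: Quaternisation turns the amine into a leaving group and mild base then effects E1cB (Hofmann-type) elimination of trimethylamine to give the conjugated C11=C13 methylene.

Step 16
Reactants: 28 (6R,7R,8R)-14-[(tert-butyldimethylsilyl)oxy]-8-(isobutyryloxy)germacra-1(10),4,11(13)-trien-12,6-olide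
Product: 29 (6R,7R,8R)-14-hydroxy-8-(isobutyryloxy)germacra-1(10),4,11(13)-trien-12,6-olide
Conditions: HF·pyridine, pyridine, THF, 0 °C
Reagents that add atoms: none
Why: Buffered fluoride desilylation frees the C14 allylic alcohol without the basic alkoxide that could add to the methylene lactone or shift the isobutyrate.

Step 17
Reactants: 29 (6R,7R,8R)-14-hydroxy-8-(isobutyryloxy)germacra-1(10),4,11(13)-trien-12,6-olide
Product: 30 (1R,6R,7R,8R,10S)-1,10-epoxy-14-hydroxy-8-(isobutyryloxy)germacra-4(Z),11(13)-dien-12,6-olide (CNP0247143.1)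
Conditions: VO(acac)2 (5 mol %), t-BuOOH (decane), CH2Cl2, 0 °C
Reagents that add atoms: tert-butyl hydroperoxide, CC(C)(C)OO
Why: Hydroxyl-directed vanadium-catalysed epoxidation acts only on the allylic-alcohol alkene C1=C10 (not on C4=C5 or the electron-poor C11=C13) and is stereospecific, so C2 and C14 stay cis on the oxirane; oxygen should be delivered to the outward face of C1=C10 in the conformer with C14 on the side of H6, giving C1 (R) and C10 (S) by substrate control.

## Compound list

1 | (S)-5-(hydroxymethyl)furan-2(5H)-one | O=C1O[C@H](CO)C=C1 | starting material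
2 | (S)-5-{[(tert-butyldimethylsilyl)oxy]methyl}furan-2(5H)-one | O=C1O[C@H](CO[Si](C)(C)C(C)(C)C)C=C1 | intermediate
3 | 1,3-dithiane | C1CSCSC1 | starting material
4 | lithium enolate of lactone 5 (C11=C12–OLi) | [Li]OC1O[C@H](CO[Si](C)(C)C(C)(C)C)[C@H](C=1)C2SCCCS2 | intermediate
5 | (4S,5S)-5-{[(tert-butyldimethylsilyl)oxy]methyl}-4-(1,3-dithian-2-yl)dihydrofuran-2(3H)-one (4,5-trans) | O=C1O[C@H](CO[Si](C)(C)C(C)(C)C)[C@H](C1)C2SCCCS2 | intermediate
6 | (4S,5S)-4-(1,3-dithian-2-yl)-5-(hydroxymethyl)dihydrofuran-2(3H)-one | O=C1O[C@H](CO)[C@H](C1)C2SCCCS2 | intermediate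
7 | (2S,3S)-3-(1,3-dithian-2-yl)-5-oxotetrahydrofuran-2-carbaldehyde | O=C1O[C@H](C=O)[C@H](C1)C2SCCCS2 | intermediate
8 | ethyltriphenylphosphonium iodide | CC[P+](c1ccccc1)(c1ccccc1)c1ccccc1.[I-] | starting material
9 | (4S,5S)-4-(1,3-dithian-2-yl)-5-[(Z)-2-iodoprop-1-en-1-yl]dihydrofuran-2(3H)-one | O=C1O[C@H](/C=C(/C)I)[C@H](C1)C2SCCCS2 | intermediate
10 | tributyl(vinyl)stannane | C=C[Sn](CCCC)(CCCC)CCCC | starting material
11 | (4S,5R)-4-(1,3-dithian-2-yl)-5-[(1Z)-2-methylbuta-1,3-dien-1-yl]dihydrofuran-2(3H)-one | O=C1O[C@H](/C=C(/C)C=C)[C@H](C1)C2SCCCS2 | intermediate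
12 | (2R,3S)-2-[(1Z)-2-methylbuta-1,3-dien-1-yl]-5-oxotetrahydrofuran-3-carbaldehyde | O=C1O[C@H](/C=C(/C)C=C)[C@H](C1)C=O | intermediate
13 | allenylboronic acid pinacol ester (4,4,5,5-tetramethyl-2-(propa-1,2-dien-1-yl)-1,3,2-dioxaborolane) | C=C=CB1OC(C)(C)C(C)(C)O1 | starting material
14 | O-pinacolboryl ether of alcohol 15 (8R) | O=C1O[C@H](/C=C(/C)C=C)[C@H](C1)[C@H](OB2OC(C)(C)C(C)(C)O2)CC#C | intermediate
15 | (4R,5R)-4-[(1R)-1-hydroxybut-3-yn-1-yl]-5-[(1Z)-2-methylbuta-1,3-dien-1-yl]dihydrofuran-2(3H)-one | O=C1O[C@H](/C=C(/C)C=C)[C@H](C1)[C@H](O)CC#C | intermediate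
16 | isobutyryl chloride | CC(C)C(Cl)=O | starting material
17 | (1R)-1-{(2R,3R)-2-[(1Z)-2-methylbuta-1,3-dien-1-yl]-5-oxotetrahydrofuran-3-yl}but-3-yn-1-yl 2-methylpropanoate | O=C1O[C@H](/C=C(/C)C=C)[C@H](C1)[C@H](OC(=O)C(C)C)CC#C | intermediate
18 | (chloromethyl)(isopropoxy)dimethylsilane | ClC[Si](C)(C)OC(C)C | starting material
19 | alkenylcopper from 17 (copper on C1, cis to the silylmethyl group on C10) | O=C1O[C@H](/C=C(/C)C=C)[C@H](C1)[C@H](OC(=O)C(C)C)C/C(C[Si](C)(C)OC(C)C)=C/[Cu] | intermediate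
20 | (1R,3Z)-4-iodo-3-{[isopropoxy(dimethyl)silyl]methyl}-1-{(2R,3R)-2-[(1Z)-2-methylbuta-1,3-dien-1-yl]-5-oxotetrahydrofuran-3-yl}but-3-en-1-yl 2-methylpropanoate | O=C1O[C@H](/C=C(/C)C=C)[C@H](C1)[C@H](OC(=O)C(C)C)C/C(C[Si](C)(C)OC(C)C)=C/I | intermediate
21 | (1R,3Z)-3-(hydroxymethyl)-4-iodo-1-{(2R,3R)-2-[(1Z)-2-methylbuta-1,3-dien-1-yl]-5-oxotetrahydrofuran-3-yl}but-3-en-1-yl 2-methylpropanoate | O=C1O[C@H](/C=C(/C)C=C)[C@H](C1)[C@H](OC(=O)C(C)C)C/C(CO)=C/I | intermediate
22 | (1R,3Z)-3-{[(tert-butyldimethylsilyl)oxy]methyl}-4-iodo-1-{(2R,3R)-2-[(1Z)-2-methylbuta-1,3-dien-1-yl]-5-oxotetrahydrofuran-3-yl}but-3-en-1-yl 2-methylpropanoate (key-step precursor) | O=C1O[C@H](/C=C(/C)C=C)[C@H](C1)[C@H](OC(=O)C(C)C)C/C(CO[Si](C)(C)C(C)(C)C)=C/I | intermediate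
23 | C2 alkylborane of 22 (9-borabicyclo[3.3.1]nonan-9-yl on C2) | O=C1O[C@H](/C=C(/C)CCB2C3CCCC2CCC3)[C@H](C1)[C@H](OC(=O)C(C)C)C/C(CO[Si](C)(C)C(C)(C)C)=C/I | intermediate
24 | (6R,7R,8R)-14-[(tert-butyldimethylsilyl)oxy]-8-(isobutyryloxy)germacra-1(10),4-dien-12,6-olide (ring-trans C1=C10, C4=C5 Z) | O=C1O[C@@H]2/C=C(/C)CC/C=C(\CO[Si](C)(C)C(C)(C)C)C[C@@H](OC(=O)C(C)C)[C@H]2C1 | intermediate
25 | lithium enolate of 24 (C11=C12–OLi) | [Li]OC1O[C@@H]2/C=C(/C)CC/C=C(\CO[Si](C)(C)C(C)(C)C)C[C@@H](OC(=O)C(C)C)[C@H]2C=1 | intermediate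
26 | 11-[(dimethylamino)methyl] derivative of 24 (C11 epimers) | O=C1O[C@@H]2/C=C(/C)CC/C=C(\CO[Si](C)(C)C(C)(C)C)C[C@@H](OC(=O)C(C)C)[C@H]2C1CN(C)C | intermediate
27 | 11-[(trimethylammonio)methyl] iodide of 24 (C11 epimers) | O=C1O[C@@H]2/C=C(/C)CC/C=C(\CO[Si](C)(C)C(C)(C)C)C[C@@H](OC(=O)C(C)C)[C@H]2C1C[N+](C)(C)C.[I-] | intermediate
28 | (6R,7R,8R)-14-[(tert-butyldimethylsilyl)oxy]-8-(isobutyryloxy)germacra-1(10),4,11(13)-trien-12,6-olide | C=C1C(=O)O[C@@H]2/C=C(/C)CC/C=C(\CO[Si](C)(C)C(C)(C)C)C[C@@H](OC(=O)C(C)C)[C@@H]12 | intermediate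
29 | (6R,7R,8R)-14-hydroxy-8-(isobutyryloxy)germacra-1(10),4,11(13)-trien-12,6-olide | C=C1C(=O)O[C@@H]2/C=C(/C)CC/C=C(\CO)C[C@@H](OC(=O)C(C)C)[C@@H]12 | intermediate
30 | (1R,6R,7R,8R,10S)-1,10-epoxy-14-hydroxy-8-(isobutyryloxy)germacra-4(Z),11(13)-dien-12,6-olide (CNP0247143.1) | C=C1C(=O)O[C@@H]2/C=C(/C)CC[C@H]3O[C@]3(CO)C[C@@H](OC(=O)C(C)C)[C@@H]12 | target

## Step count and risks

Total step count: 17. Longest linear sequence: 17 steps (from 1 to 30; the Grignard reagent from 18 is made within step 10).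

Steps most likely to fail:

1. Step 13 (macrocyclisation). Ring strain in closing a ten-membered ring with a ring-trans trisubstituted alkene may let oligomerisation, protodeboronation or base hydrolysis of the esters win over ring closure. The fallback sets out from 22 and comes back at 24, forming the same C1–C2 bond from an organozinc without aqueous base. Borane 23 is made as before but oxidised (NaBO3·4H2O, THF/H2O) to the C2 primary alcohol F1. Appel iodination (I2, PPh3, imidazole) gives the C2 primary iodide F2. Zinc dust with LiCl in THF inserts into the primary C–I bond in preference to the alkenyl iodide, giving the alkylzinc iodide F3. This is added slowly to Pd2(dba)3 and tri(2-furyl)phosphine in THF/NMP at high dilution (intramolecular Negishi coupling) to give 24.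

2. Step 10 (carbocupration–iodination). The organocopper may add sluggishly or with the reverse regiochemistry next to the homopropargylic ester, or deprotonate the alkyne. The fallback sets out from 17 and comes back at 22, replacing steps 10–12. Rhodium-catalysed silylformylation (Me2PhSiH, CO, Rh4(CO)12 cat., toluene) adds silicon to C1 and the formyl group to C10 in syn fashion, giving the (Z)-β-silyl enal F4. Luche reduction (NaBH4, CeCl3·7H2O, MeOH, −40 °C) gives the allylic alcohol F5, and TBSCl/imidazole gives the silyl ether F6. Iododesilylation with retention (N-iodosuccinimide, hexafluoroisopropanol, 0 °C) then gives 22.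

3. Step 8 (C8 propargylation). Facial selectivity may be poor or reversed if the C7 stereocentre overrides the catalyst. The fallback sets out from 12 and comes back at 17. The 8S epimer is made on purpose with the enantiomeric (S)-TRIP catalyst, through the (8S)-O-pinacolboryl ether F7, to give the (8S)-alcohol F8. Mitsunobu esterification with isobutyric acid (PPh3, DIAD, toluene, 0 °C to rt) then inverts C8 and installs the isobutyrate in one operation, giving 17.

## Further compounds

F1 | step 13 | C2 primary alcohol from 22 (2-hydroxyethyl in place of the C2=C3 vinyl) | O=C1O[C@H](/C=C(/C)CCO)[C@H](C1)[C@H](OC(=O)C(C)C)C/C(CO[Si](C)(C)C(C)(C)C)=C/I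
F2 | step 13 | C2 primary iodide | O=C1O[C@H](/C=C(/C)CCI)[C@H](C1)[C@H](OC(=O)C(C)C)C/C(CO[Si](C)(C)C(C)(C)C)=C/I
F3 | step 13 | C2 alkylzinc iodide | O=C1O[C@H](/C=C(/C)CC[Zn]I)[C@H](C1)[C@H](OC(=O)C(C)C)C/C(CO[Si](C)(C)C(C)(C)C)=C/I
F4 | step 10 | (Z)-β-(dimethylphenylsilyl) enal (formyl on C10, silicon on C1) | O=C1O[C@H](/C=C(/C)C=C)[C@H](C1)[C@H](OC(=O)C(C)C)C/C(C=O)=C/[Si](C)(C)c1ccccc1
F5 | step 10 | C14 allylic alcohol with C1 dimethylphenylsilyl group | O=C1O[C@H](/C=C(/C)C=C)[C@H](C1)[C@H](OC(=O)C(C)C)C/C(CO)=C/[Si](C)(C)c1ccccc1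
F6 | step 10 | C14 tert-butyldimethylsilyl ether with C1 dimethylphenylsilyl group | O=C1O[C@H](/C=C(/C)C=C)[C@H](C1)[C@H](OC(=O)C(C)C)C/C(CO[Si](C)(C)C(C)(C)C)=C/[Si](C)(C)c1ccccc1
F7 | step 8 | (8S)-O-pinacolboryl ether | O=C1O[C@H](/C=C(/C)C=C)[C@H](C1)[C@@H](OB2OC(C)(C)C(C)(C)O2)CC#C
F8 | step 8 | (4R,5R)-4-[(1S)-1-hydroxybut-3-yn-1-yl]-5-[(1Z)-2-methylbuta-1,3-dien-1-yl]dihydrofuran-2(3H)-one | O=C1O[C@H](/C=C(/C)C=C)[C@H](C1)[C@@H](O)CC#C
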